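The readings stem from a simulated flask from invented constants.

At 40 min the question was whether the route in mattered, since zeta, delta, gamma and eta each received 0.032 M of starting complex and 0.0384 M of incoming ligand.

| setting | ash | oak | elm | birch | zeta | delta | gamma | eta |
|---|---|---|---|---|---|---|---|---|
| starting complex | 0.032 M | 0.032 M | 0.032 M | 0.016 M | 0.032 M | 0.032 M | 0.032 M | 0.032 M (fed, over 8.0 min) |
| incoming ligand | 0.0384 M | 0.019 M | 0.029 M | 0.0384 M | 0.0384 M (fed, over 8.0 min) | 0.0384 M (in portions, 5, over 8.0 min) | 0.0384 M | 0.0384 M |
| remark | run made earlier | run made earlier | run made earlier | run made earlier | all else is in the flask from the start; the feed brings no volume worth counting | first portion at the start, last at 8.0 min | everything together at the start | all else is in the flask from the start; the feed brings no volume worth counting |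
| time |  |  |  |  | 40 min | 40 min | 40 min | 40 min |

- ash (time / min: over-reaction product / %, complex with three exchanged / %, starting complex / %): 10.0: 16.1, 2.0, 28.6; 20.0: 19.5, 1.1, 28.5; 30.0: 21.5, 0, 29.2; 40.0: 22.8, 0.2, 29.9
- oak (time / min: over-reaction product / %, complex with three exchanged / %, starting complex / %): 12.0: 3.9, 1.2, 33.0; 25.0: 6.5, 0.5, 34.1; 40.0: 8.8, 0, 34.1; 50.0: 8.9, 0.9, 34.5
- elm (time / min: over-reaction product / %, complex with three exchanged / %, starting complex / %): 6.00: 6.9, 2.8, 29.7; 15.0: 11.5, 1.3, 30.5; 30.0: 14.2, 1.4, 30.8; 50.0: 17.1, 0.6, 31.8
- birch (time / min: over-reaction product / %, complex with three exchanged / %, starting complex / %): 12.0: 37.8, 2.6, 19.0; 25.0: 44.6, 0.5, 19.1; 40.0: 46.7, 0.2, 20.0; 50.0: 48.1, 0.4, 19.4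

(readings scatter by 0.5 percentage points)

- which flask leads in amount of over-reaction product, in percent of the starting complex charged ("all alike" within 1.5 percentage points) (zeta / delta / gamma / eta / all alike)
- how much over-reaction product is there at the end, in percent of the starting complex charged: zeta
- how much over-reaction product is there at the end, in percent of the starting complex charged: delta
- how much over-reaction product is there at the end, in percent of the starting complex charged: gamma
- how much over-reaction product is there at the end, in percent of the starting complex charged: eta

- the numbers in the tables scatter with a standard deviation of 0.5 percentage points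

I turned the readings at 40.0 min into concentrations. Over-reaction product stood at 0.00730 M in ash and 0.00747 M in birch, level although birch had half the complex, so the incoming ligand looked like the limiting reagent for this product. The straight line through oak and ash has a slope of 0.231: this is the ligand yield, the over-reaction product gained by that time for each extra mole of ligand charged to 0.032 M of starting complex. The line reaches zero at a charge of 0.00681 M.

But two points always make a line. So I tested it on elm, where it gave 16.0 %, and the elm readings were 14.2 % at 30.0 min and 17.1 % at 50.0 min, on either side of that value.

The line puts zeta, delta, gamma and eta at ash's level, 22.8 %. But ash had everything in at the start, whereas the slow additions in zeta and delta arrived on average 4.00 min late. Ash's late rise, multiplied by that delay, came by my estimate to 0.52 points, less than the margin of 1.5 points. Eta raised a second doubt, since its complex met excess ligand, as in birch, which read 37.8 % at 12.0 min. Yet birch's concentration at 40.0 min stood level with ash's, so I gave eta the same delay. I committed to all alike, with gamma near 22.8 % and the others near 22.3 %.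

The forecast differed: it named eta as leader, with zeta 20.5 %, delta 21 %, gamma 23 % and eta 27 %. Its ground was: “Feeding the complex into full ligand favours over-reaction, as birch does”.

The flasks gave zeta 22.1 %, delta 22.1 %, gamma 22.7 % and eta 22.7 %, so the verdict was all alike.

    starting complex + incoming ligand ⇌ leaving ligand + complex with one exchanged (K = 1.20, k = 0.970 /M/s)
    complex with one exchanged + incoming ligand ⇌ leaving ligand + complex with two exchanged (K = 1.60, k = 6.70 /M/s)
    complex with two exchanged + incoming ligand ⇌ leaving ligand + complex with three exchanged (K = 0.930, k = 0.720 /M/s)
    complex with three exchanged + incoming ligand → over-reaction product (k = 0.740 /M/s)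
    starting complex ⇌ dormant form (K = 1.30, k = 0.00910 /s)

The forecast and the flasks parted on the leader, since eta stood level with gamma. I then put the ligand yield of 0.231 to a neighbouring flask, like eta but charged with 0.096 M of incoming ligand. The line gave 64.4 % of over-reaction product for that flask. The flask itself gave 62.9 % at 40 min.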